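Time is the wrong dial on this run: in the south run the solid substrate reads 40.4% at 0.333 h and 0% at 0.667 h, and the target then sits near 93.0% out to 4.00 h. So watch the protic impurity.

| setting | north-west | south-west | south | flask |
|---|---|---|---|---|
| solid substrate | 0.034 M | 0.075 M | 0.050 M | 0.050 M |
| coupling partner | 0.10 M | 0.10 M | 0.10 M | 0.100 M |
| protic impurity | 2.5 mM | 2.5 mM | 3.8 mM | 2.50 mM |
| remark | run made earlier | run made earlier | run made earlier |  |
| time |  |  |  | 5.0 h |

| run | time / h | target / % | solid substrate / % |
|---|---|---|---|
| north-west | 0.833 | 95.3 | 0 |
| north-west | 1.50 | 97.2 | 0 |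
| north-west | 2.50 | 96.4 | 0 |
| north-west | 3.00 | 96.7 | 1.0 |
| north-west | 4.00 | 96.1 | 0 |
| south-west | 0.833 | 86.0 | 7.3 |
| south-west | 1.50 | 97.0 | 1.0 |
| south-west | 2.50 | 96.2 | 0 |
| south-west | 3.00 | 96.1 | 0 |
| south-west | 4.00 | 98.5 | 0.9 |
| south | 0.333 | 52.5 | 40.4 |
| south | 0.667 | 93.0 | 0 |
| south | 1.00 | 94.6 | 0.6 |
| south | 2.00 | 92.9 | 1.9 |
| south | 4.00 | 91.6 | 1.3 |

(readings scatter by 1 percentage point)

- as a solid, counted per litre of solution: solid substrate
- at the start none of the solid substrate is in solution

1. how much target there is at 5.0 h, in percent of the solid substrate charged
2. the change that raises the amount of target at 5.0 h, in percent of the solid substrate charged most ("none" if none brings more than 2 percentage points) (alpha / epsilon / zeta / none)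
3. amount of target at 5.0 h, in percent of the solid substrate charged, after alpha

- alpha: doubling the amount of coupling partner, all else as stated
- epsilon: doubling the solubility of the solid substrate, all else as stated
- zeta: doubling the dissolution coefficient of the solid substrate, all else as stated

Read the recipes against each other: the south run and your flask share 0.050 M of solid substrate and differ in impurity, 3.8 mM against 2.50 mM. That shared charge makes the south run the one to read. Its missing 7 percentage points of 0.050 M is 3.49 mM of substrate, against 3.8 mM of impurity charged. Call that ratio the impurity toll, 0.918: substrate lost per impurity charged, read in the south run at 0.050 M of solid substrate, as a reading with its scatter.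

Charge your flask the toll: 2.50 mM on 0.050 M costs 4.6 points, so I commit to 95.4%. The coupling partner already stands at 2.00 equivalents, so my figure after alpha stays the same.

The forecast says 96.5%, 97.3% after alpha, and none for the best change, on the ground that "The loss therefore follows the impurity, not the substrate load or time". My figure for the flask is lower.

The flask gives 95.9%, and 95.9% after alpha. The best change is none: alpha gains 0.012 points, epsilon 1.2 points, zeta 1.1 points, the largest under 2 points, so the forecast held. With the quenching step struck out the answer is 100%. The toll reckoned 4.6 points for this flask, and its quenched substrate stands at 4.14% at 5.00 h.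

    solid substrate ⇌ dissolved substrate, rate k1*(cs1 - [dissolved substrate]) while solid is left; crystals form when [dissolved substrate] > cs1 (solubility = 35.0 mM, k = 6.48 × 10⁻⁴ s⁻¹)
    dissolved substrate + coupling partner → target (k = 0.525 L mol⁻¹ s⁻¹)
    solid substrate + protic impurity → quenched substrate (k = 0.0336 L mol⁻¹ s⁻¹)

Now take a second flask, like yours but with 0.12 M of solid substrate. The toll, carried over as an estimate from the south run's charge, leaves 98.1%, but the coupling partner covers 83.3% of that charge, so expect the lower figure. That flask gives 83.3%, with 0% of its coupling partner left: there it is the limiting reagent.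

The runs are calculated from invented constants; noise was put on by code.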